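## Structural features

The target is an isoflavone, a 4H-chromen-4-one in which benzene ring A and pyranone ring C share the C4a–C8a bond and a 2,4,5-trimethoxyphenyl ring B is joined to C3 by the single C3–C1' bond. Ring A is fully differentiated: C5 carries a free hydroxyl hydrogen-bonded to the C4 carbonyl, C6 a 3-methylbut-2-enyl (prenyl) chain, C7 a methoxy group and C8 a hydrogen. There is no stereocentre, and the prenyl double bond ends in two identical methyl groups, so no configuration has to be set. Three parts are fragile: the prenyl group, which cyclises onto a neighbouring phenol or hydrates under acid; the pyranone ring, which is opened by hydroxide attacking C2 and is photoactive at short wavelength; and the chelated 5-hydroxyl, which must stay free while the 7-oxygen is methylated. The real difficulty is regiochemical: prenylation of a 5,7-dioxygenated ring A by classical means competes between C6, C8 and oxygen, and the two oxygens must then be told apart. The key step avoids this by building ring A on the C2=C3 double bond of a preformed pyranone, which becomes the C8a=C4a bond. The contiguous row C5(OH)–C6(prenyl)–C7(O) is the 1-hydroxy-2-alkyl-3-siloxy pattern that a ketene/siloxyalkyne benzannulation leaves on a new benzene ring, with prenyl delivered by the alkyne and the two oxygens delivered already differentiated.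

## Logic of the disconnections

19 to 17: the O–CH3 bond at C7 is cut and replaced by O–Si. This methyl is the only atom of the target that the annulation does not deliver. In 17 the two ring A oxygens are already different (free chelated phenol at C5, silyl ether at C7). The forward step must unmask the 7-oxygen without acid and methylate it without touching the 5-hydroxyl. Fluoride and a methyl halide in one flask, through 18, should do this.

17 to 8 and 12: the four ring A bonds C8–C8a, C7–C8, C5–C6 and C4a–C5 are cut. Checked atom by atom, C5 is the acyl carbon and C8 the diazo carbon of 8, C6 and C7 are the alkyne carbons of 12, and pyranone C2/C3 of 8 become C8a/C4a. The ketene carbonyl carbon of 13 is therefore the future C5 and its CH the future C8. A pentasubstituted benzene is reduced to a monocyclic pyranone and a linear alkyne, joined convergently. The forward step needs a Wolff shift of the pyranonyl group, a regioselective (2+2) addition, ring closure at pyranone C3, and light that only the diazo group absorbs.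

8 to 6 (through 7): the bond between the acyl carbon and the diazo carbon is cut, because a diazomethyl ketone is the one-carbon acyl derivative of a carboxylic acid. The gain is a stable acid in place of a light-sensitive diazo compound. The forward step must acylate a diazomethyl nucleophile without adding it across the electron-poor pyranone double bonds.

6 to 5 to 3 and 4: after an ester/acid interchange, the bond between pyranone C5 and the aryl carbon (future C3–C1') is cut. Ring B then comes intact from 4 and the pyranone from an enol triflate. The coupling must tolerate a base-sensitive triflate and an ester. The ester must later be cleaved without hydroxide, which would open the pyranone, so acid hydrolysis is planned.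

3 to 2 to 1: only the O–S bond and the ester O–C bond are cut. 1 already has the carboxyl on the carbon that becomes C8a and the hydroxyl on the carbon that becomes C3, so no ring synthesis is needed. The forward steps must sulfonylate the enolic hydroxyl without attacking the pyranone carbonyl oxygen.

12 to 11 to 10 to 9: the O–Si bond is cut, then one alkyne carbon is removed as a one-carbon unit (ester-to-ynolate homologation), then the ester alkyl group. The forward homologation must add a dibromomethyl anion to the ester carbonyl faster than the doubly activated α-CH2 is deprotonated. The esterification must avoid acid, which would lactonise 9 or move its double bond.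

## Other disconnections considered

Alternative 1: The cut runs through ring C at C3–C4 and O1–C2. In the forward sense (E)-[2-methoxy-1-(2,4,5-trimethoxyphenyl)ethenyl]lithium A3 would add to the carbonyl of 7-methoxy-5-(methoxymethoxy)-2,2-dimethyl-6-(3-methylbut-2-enyl)-4H-1,3-benzodioxin-4-one A2. Collapse of the adduct would open the acetonide and set a phenoxide free, which would close ring C by addition to the β-methoxy enone and loss of methoxide. The product would be 7-methoxy-5-(methoxymethoxy)-6-(3-methylbut-2-enyl)-3-(2,4,5-trimethoxyphenyl)-4H-chromen-4-one A1, one acetal cleavage from the target.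
- In favour: the acetonide masks acid and phenol at once, ring B and C2 arrive together, and the whole sequence is polar chemistry at low temperature.
- Against: A2 already contains the complete ring A, so the C6-versus-C8 prenylation problem and the protection of a chelated hydroxyl are only moved into the fragment synthesis. A3 has lithium and methoxide on adjacent carbons and can eliminate to an arylalkyne. The carbonyl of A2 is flanked by an ortho substituent. The final acidic acetal removal takes place next to a prenyl group ortho to the freed phenol.
- Comparison: on mechanism and handling this alternative is the better, since it needs neither diazo compounds nor light. On structure the chosen plan is stronger, because the annulation itself creates the ring A substitution pattern. On step economy the two are probably equal at best, since A2 and A3 each need several steps and a deprotection follows.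

Alternative 2: The cut removes ring B (C5'–C6', C1'–C2' and C2'–C3'). In the forward sense the Fischer carbene pentacarbonyl[methoxy(1-methoxyethenyl)methylidene]chromium A6, of formula (CO)5Cr=C(OMe)C(OMe)=CH2, would react with 3-ethynyl-5,7-dimethoxy-6-(3-methylbut-2-enyl)-4H-chromen-4-one A5 by alkyne insertion, CO insertion and electrocyclisation (Dötz benzannulation). The product would be 3-(2-hydroxy-4,5-dimethoxyphenyl)-5,7-dimethoxy-6-(3-methylbut-2-enyl)-4H-chromen-4-one A4. The 2'-hydroxyl would then be methylated and the 5-methyl ether removed.
- In favour: the regiochemistry of terminal alkynes in this reaction is dependable (the large substituent ends ortho to the new phenol), and the 2',4',5'-oxygen pattern appears in one step. On predictability of regiochemistry it is the equal of the chosen plan.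
- Against: the annulation is spent on ring B, which is commercially available ready-made, while the hard ring A must still be made classically inside A5. Chromium is used stoichiometrically. An alkyne conjugated to the chromone carbonyl is electron-poor and a weaker partner. Two adjustments follow, one of them a Lewis-acid demethylation beside the prenyl group.
- Comparison: on structure and step economy the chosen plan is clearly ahead. On mechanism both are pericyclic cascades of similar complexity.

Alternative 3: The cut runs through ring C at O1–C8a and C4–C4a. In the forward sense CsF would release an aryne from 3,5-dimethoxy-4-(3-methylbut-2-enyl)-2-(trimethylsilyl)phenyl trifluoromethanesulfonate A8. The enolate oxygen of methyl (Z)-3-hydroxy-2-(2,4,5-trimethoxyphenyl)prop-2-enoate A9 would add to the aryne carbon remote from the methoxy group (future C8a), and the aryl anion at C4a would then attack the ester. The product would be 5,7-dimethoxy-6-(3-methylbut-2-enyl)-3-(2,4,5-trimethoxyphenyl)-4H-chromen-4-one A7.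
- In favour: it is the most convergent proposal, forming both ring C bonds in one mild operation. The inductive effect of the neighbouring methoxy group steers the nucleophile to the correct aryne carbon. Prenyl sits between two identical methoxy groups in A8, so the C6/C8 question does not arise. On that point it equals the chosen plan, and on convergence it is probably the better.
- Against: stabilised enolates tend to attack arynes through carbon, leading to insertion into the C–C bond, so O-selectivity is not assured. The prenyl alkene is an ene partner for arynes. A7 ends with a 5-methyl ether whose selective removal needs a Lewis acid beside the prenyl group. A8 itself needs a silylation/triflation sequence.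
- Comparison: the chosen plan delivers the 5-hydroxyl free and needs no demethylation. The price is the hazard of diazomethane and a photochemical step on a new substrate.

Key step: step 8

Remark on the chemistry: diazomethane is used in one step only, as a dilute solution at 0 °C. A diazomethane-free path to 8 is given among the fallbacks.

## Steps

Step 1
Reactants: 1 comenic acid (5-hydroxy-4-oxo-4H-pyran-2-carboxylic acid)
Product: 2 methyl 5-hydroxy-4-oxo-4H-pyran-2-carboxylate
Conditions: MeOH, H2SO4 (cat.), reflux
Reagents that add atoms: methanol, CO
Why: Fischer esterification; the enolic 5-hydroxyl does not react, and the ester masks the acid during triflation and coupling.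

Step 2
Reactants: 2 methyl 5-hydroxy-4-oxo-4H-pyran-2-carboxylate
Product: 3 methyl 4-oxo-5-[(trifluoromethylsulfonyl)oxy]-4H-pyran-2-carboxylate
Conditions: PhNTf2, Et3N, CH2Cl2, 0 °C → 20 °C
Reagents that add atoms: N-phenylbis(trifluoromethanesulfonimide), O=S(=O)(N(c1ccccc1)S(=O)(=O)C(F)(F)F)C(F)(F)F
Why: O-sulfonylation of an acidic enolic hydroxyl; the mild triflyl donor is preferred to Tf2O, which could also activate the nucleophilic pyranone carbonyl oxygen.

Step 3
Reactants: 3 methyl 4-oxo-5-[(trifluoromethylsulfonyl)oxy]-4H-pyran-2-carboxylate; 4 2,4,5-trimethoxyphenylboronic acid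
Product: 5 methyl 4-oxo-5-(2,4,5-trimethoxyphenyl)-4H-pyran-2-carboxylate
Conditions: Pd(PPh3)4 (5 mol %), K3PO4, KBr, 1,4-dioxane, 85 °C
Reagents that add atoms: none
Why: Suzuki–Miyaura coupling; zerovalent palladium should insert readily into the electron-poor enol triflate. Anhydrous phosphate limits S–O cleavage of the triflate and ester hydrolysis, and an excess of 4 covers protodeboronation of the electron-rich boronic acid.

Step 4
Reactants: 5 methyl 4-oxo-5-(2,4,5-trimethoxyphenyl)-4H-pyran-2-carboxylate
Product: 6 4-oxo-5-(2,4,5-trimethoxyphenyl)-4H-pyran-2-carboxylic acid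
Conditions: 6 M aq HCl, AcOH, 90 °C
Reagents that add atoms: water, O
Why: acid-catalysed ester hydrolysis; hydroxide is avoided because it can add at the unsubstituted pyranone C6 and open the ring, whereas the pyranone and the aryl methyl ethers tolerate aqueous HCl.

Step 5
Reactants: 6 4-oxo-5-(2,4,5-trimethoxyphenyl)-4H-pyran-2-carboxylic acid
Product: 8 2-(2-diazoacetyl)-5-(2,4,5-trimethoxyphenyl)-4H-pyran-4-one, via acid chloride 7 (not isolated)
Conditions: (COCl)2 (1.1 equiv), DMF (cat.), CH2Cl2, 0 °C → 20 °C; evaporate; CH2N2 (3 equiv), Et2O/THF, 0 °C
Reagents that add atoms: diazomethane, C=[N+]=[N-]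
Why: acid chloride formation followed by Arndt–Eistert-type acylation of diazomethane; 7 has no α-hydrogen, so no ketene can form. Excess diazomethane removes HCl (otherwise a chloromethyl ketone would form), and the low temperature favours acylation over dipolar cycloaddition to the pyranone.

Step 6
Reactants: 9 4-methylpent-3-enoic acid
Product: 10 ethyl 4-methylpent-3-enoate
Conditions: EtI, K2CO3, DMF, 20 °C
Reagents that add atoms: iodoethane, CCI
Why: carboxylate O-alkylation (SN2); acid-catalysed esterification is avoided because strong acid would lactonise this β,γ-unsaturated acid or shift its double bond into conjugation.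

Step 7
Reactants: 10 ethyl 4-methylpent-3-enoate
Product: 12 triisopropyl[(5-methylhex-4-en-1-yn-1-yl)oxy]silane, via lithium ynolate 11 (not isolated)
Conditions: CH2Br2, lithium 2,2,6,6-tetramethylpiperidide (2.2 equiv), THF, −78 °C; n-BuLi, −78 °C → 20 °C; i-Pr3SiOTf, −78 → 0 °C
Reagents that add atoms: dibromomethane, BrCBr; triisopropylsilyl trifluoromethanesulfonate, CC(C)[Si](OS(=O)(=O)C(F)(F)F)(C(C)C)C(C)C
Why: Kowalski ester homologation: LiCHBr2 adds to the ester, then bromine–lithium exchange and a carbenoid 1,2-shift of the prenyl group give ynolate 11. The bulky, hard silyl triflate traps 11 on oxygen.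

Step 8
Reactants: 8 2-(2-diazoacetyl)-5-(2,4,5-trimethoxyphenyl)-4H-pyran-4-one; 12 triisopropyl[(5-methylhex-4-en-1-yn-1-yl)oxy]silane
Product: 17 5-hydroxy-6-(3-methylbut-2-enyl)-7-[(triisopropylsilyl)oxy]-3-(2,4,5-trimethoxyphenyl)-4H-chromen-4-one, via pyranonylketene 13 (not isolated), via cyclobutenone 14 (not isolated), via dienylketene 15 (not isolated), via cyclohexadienone 16 (not isolated)
Conditions: hν (405–450 nm LED), 12 (1.5 equiv), degassed ClCH2CH2Cl, 20 °C; then 80 °C
Reagents that add atoms: none
Why: This is the Danheiser benzannulation in its photo-Wolff form, known for aryl, heteroaryl and vinyl diazomethyl ketones with siloxyalkynes; the 4-pyranone is an untested member of that class, its C2=C3 bond taking the vinyl role. Light absorbed in the diazo n→π* band expels N2 and the pyranonyl group shifts from the acyl carbon to the diazo carbon (new C8–C8a bond), giving ketene 13, whose carbonyl carbon is the future C5. A (2+2) cycloaddition then joins the electrophilic ketene carbon to the nucleophilic, prenyl-bearing carbon of 12 (C5–C6) and the ketene CH to the siloxy carbon (C7–C8), giving 14. A four-electron conrotatory opening of 14 breaks the old C5–C8 bond to give 15; it is reversible, so material drains through the isomer with the pyranonyl group cis to the ketenyl carbon. Ring A closes by a six-electron disrotatory electrocyclisation between the ketene carbon and pyranone C3 (C4a–C5), and dienone 16, whose C4a–H lies between two carbonyls, enolises to the aromatic 5-phenol. No stereocentre remains in 17, so none has to be controlled. Regiochemistry rests on the polarisation of the ynol ether (prenyl at C6, silyloxy at C7) and on the pyranonyl carbon having only one carbon neighbour (C3, the other being the ring oxygen), so only the linear chromone can form. Chemoselectivity rests on three points: at 405–450 nm only the diazoketone should absorb, so pyranone and product are not excited; the prenyl alkene is far less nucleophilic towards the ketene than the ynol ether; and the product phenol is tied to the C4 carbonyl and should resist acylation by remaining ketene.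

Step 9
Reactants: 17 5-hydroxy-6-(3-methylbut-2-enyl)-7-[(triisopropylsilyl)oxy]-3-(2,4,5-trimethoxyphenyl)-4H-chromen-4-one
Product: 19 5-hydroxy-7-methoxy-6-(3-methylbut-2-enyl)-3-(2,4,5-trimethoxyphenyl)-4H-chromen-4-one, via caesium phenoxide 18 (not isolated)
Conditions: CsF, MeI (1.2 equiv), DMF, 0 °C → 20 °C
Reagents that add atoms: iodomethane, CI
Why: fluoride cleaves the aryl silyl ether to phenoxide 18, which is methylated in the same flask (Williamson ether synthesis). The 5-hydroxyl is locked in a hydrogen bond to the C4 carbonyl and is much less acidic and nucleophilic, so it should stay free. No acid is used, so the prenyl group is not at risk.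

## Compound list

1 | comenic acid (5-hydroxy-4-oxo-4H-pyran-2-carboxylic acid) | O=C(O)c1cc(=O)c(O)co1 | starting material
2 | methyl 5-hydroxy-4-oxo-4H-pyran-2-carboxylate | COC(=O)c1cc(=O)c(O)co1 | intermediate
3 | methyl 4-oxo-5-[(trifluoromethylsulfonyl)oxy]-4H-pyran-2-carboxylate | COC(=O)c1cc(=O)c(OS(=O)(=O)C(F)(F)F)co1 | intermediate
4 | 2,4,5-trimethoxyphenylboronic acid | COc1cc(OC)c(B(O)O)cc1OC | starting material
5 | methyl 4-oxo-5-(2,4,5-trimethoxyphenyl)-4H-pyran-2-carboxylate | COC(=O)c1cc(=O)c(-c2cc(OC)c(OC)cc2OC)co1 | intermediate
6 | 4-oxo-5-(2,4,5-trimethoxyphenyl)-4H-pyran-2-carboxylic acid | O=C(O)c1cc(=O)c(-c2cc(OC)c(OC)cc2OC)co1 | intermediate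
7 | 4-oxo-5-(2,4,5-trimethoxyphenyl)-4H-pyran-2-carbonyl chloride | O=C(Cl)c1cc(=O)c(-c2cc(OC)c(OC)cc2OC)co1 | intermediate
8 | 2-(2-diazoacetyl)-5-(2,4,5-trimethoxyphenyl)-4H-pyran-4-one | COc1cc(OC)c(-c2coc(C(=O)C=[N+]=[N-])cc2=O)cc1OC | intermediate
9 | 4-methylpent-3-enoic acid | CC(C)=CCC(=O)O | starting material
10 | ethyl 4-methylpent-3-enoate | CCOC(=O)CC=C(C)C | intermediate
11 | lithium 5-methylhex-4-en-1-yn-1-olate | [Li+].[O-]C#CCC=C(C)C | intermediate
12 | triisopropyl[(5-methylhex-4-en-1-yn-1-yl)oxy]silane | CC(C)=CCC#CO[Si](C(C)C)(C(C)C)C(C)C | intermediate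
13 | 2-(2-oxoethenyl)-5-(2,4,5-trimethoxyphenyl)-4H-pyran-4-one (pyranonylketene) | COc1cc(OC)c(-c2coc(C=C=O)cc2=O)cc1OC | intermediate
14 | racemic 2-(3-methylbut-2-enyl)-4-[4-oxo-5-(2,4,5-trimethoxyphenyl)-4H-pyran-2-yl]-3-[(triisopropylsilyl)oxy]cyclobut-2-en-1-one | COc1cc(OC)c(-c2coc(C3C(=O)C(CC=C(C)C)=C3O[Si](C(C)C)(C(C)C)C(C)C)cc2=O)cc1OC | intermediate
15 | 2-[(1E)-3-(3-methylbut-2-enyl)-4-oxo-2-[(triisopropylsilyl)oxy]buta-1,3-dien-1-yl]-5-(2,4,5-trimethoxyphenyl)-4H-pyran-4-one (dienylketene) | COc1cc(OC)c(-c2coc(/C=C(/O[Si](C(C)C)(C(C)C)C(C)C)C(CC=C(C)C)=C=O)cc2=O)cc1OC | intermediate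
16 | racemic 6-(3-methylbut-2-enyl)-7-[(triisopropylsilyl)oxy]-3-(2,4,5-trimethoxyphenyl)-4aH-chromene-4,5-dione | COc1cc(OC)c(C2=COC3=CC(O[Si](C(C)C)(C(C)C)C(C)C)=C(CC=C(C)C)C(=O)C3C2=O)cc1OC | intermediate
17 | 5-hydroxy-6-(3-methylbut-2-enyl)-7-[(triisopropylsilyl)oxy]-3-(2,4,5-trimethoxyphenyl)-4H-chromen-4-one | COc1cc(OC)c(-c2coc3cc(O[Si](C(C)C)(C(C)C)C(C)C)c(CC=C(C)C)c(O)c3c2=O)cc1OC | intermediate
18 | caesium 5-hydroxy-6-(3-methylbut-2-enyl)-4-oxo-3-(2,4,5-trimethoxyphenyl)-4H-chromen-7-olate | [Cs+].COc1cc(OC)c(-c2coc3cc([O-])c(CC=C(C)C)c(O)c3c2=O)cc1OC | intermediate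
19 | 5-hydroxy-7-methoxy-6-(3-methylbut-2-enyl)-3-(2,4,5-trimethoxyphenyl)-4H-chromen-4-one | COc1cc(OC)c(-c2coc3cc(OC)c(CC=C(C)C)c(O)c3c2=O)cc1OC | target

## Step count and least certain steps

Total: 9 steps. Longest linear sequence: 7 steps (steps 1, 2, 3, 4, 5, 8, 9); the siloxyalkyne branch (steps 6 and 7) joins at step 8.

Step 8 (key step). The most likely failure is competitive light absorption by the arylpyranone or the isoflavone product, leading to photodegradation. The second is a slow six-electron closure onto the electron-poor pyranone carbon, which would let the dienylketene dimerise or be trapped. The fallback generates the same ketene in the dark. It sets out from 8, which undergoes a Wolff rearrangement in aqueous dioxane with PhCO2Ag and Et3N to give 2-[4-oxo-5-(2,4,5-trimethoxyphenyl)-4H-pyran-2-yl]acetic acid F1. Oxalyl chloride converts this into 2-[4-oxo-5-(2,4,5-trimethoxyphenyl)-4H-pyran-2-yl]acetyl chloride F2. Slow addition of F2 to Et3N and 12 in toluene should give ketene 13 by dehydrochlorination, and its (2+2) adduct 14 is where the fallback rejoins the route; heating then leads to 17.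

Step 7. The α-CH2 of 10 is both allylic and α to the ester, so deprotonation by the lithium amide or by LiCHBr2 may outrun carbonyl addition, returning 10 or its conjugated isomer. The fallback makes the ynolate by oxidising an acetylide. It sets out from 10, which is reduced with i-Bu2AlH at −78 °C to 4-methylpent-3-enal F3. CBr4 and PPh3 convert this into 1,1-dibromo-5-methylhexa-1,4-diene F4. Two equivalents of n-BuLi give lithium 5-methylhex-4-en-1-ynide F5. Oxidation of F5 with LiOOt-Bu gives 11, where the fallback rejoins the route before silylation to 12.

Step 5. Diazomethane may add as a 1,3-dipole across the activated pyranone double bonds, or the diazoketone may be converted by HCl into a chloromethyl ketone. The fallback avoids diazomethane. It sets out from 7, which acylates Meldrum's acid (pyridine, CH2Cl2) to give 5-{hydroxy[4-oxo-5-(2,4,5-trimethoxyphenyl)-4H-pyran-2-yl]methylidene}-2,2-dimethyl-1,3-dioxane-4,6-dione F6. Heating in aqueous acetic acid gives 2-acetyl-5-(2,4,5-trimethoxyphenyl)-4H-pyran-4-one F7. Its lithium enolate (LiN(SiMe3)2, −78 °C) is trifluoroacetylated with CF3CO2CH2CF3 to 4,4,4-trifluoro-1-[4-oxo-5-(2,4,5-trimethoxyphenyl)-4H-pyran-2-yl]butane-1,3-dione F8. Detrifluoroacetylative diazo transfer (MsN3, Et3N, H2O, MeCN) then gives 8, where the fallback rejoins the route.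

Step 3. Base may cleave the S–O bond of the triflate and return 2, and the electron-rich, ortho-substituted boronic acid 4 may protodeboronate before transmetalation. The fallback is a base-free organozinc coupling. It sets out from 3, which is coupled (Pd(PPh3)4, THF, 50 °C) with chlorido(2,4,5-trimethoxyphenyl)zinc F9, made from 1-bromo-2,4,5-trimethoxybenzene with n-BuLi and ZnCl2. This Negishi coupling gives 5, where the fallback rejoins the route.

## Further compounds

F1 | step 8 | 2-[4-oxo-5-(2,4,5-trimethoxyphenyl)-4H-pyran-2-yl]acetic acid | O=C(O)Cc1cc(=O)c(-c2cc(OC)c(OC)cc2OC)co1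
F2 | step 8 | 2-[4-oxo-5-(2,4,5-trimethoxyphenyl)-4H-pyran-2-yl]acetyl chloride | O=C(Cl)Cc1cc(=O)c(-c2cc(OC)c(OC)cc2OC)co1
F3 | step 7 | 4-methylpent-3-enal | CC(C)=CCC=O
F4 | step 7 | 1,1-dibromo-5-methylhexa-1,4-diene | CC(C)=CCC=C(Br)Br
F5 | step 7 | lithium 5-methylhex-4-en-1-ynide | [Li+].[C-]#CCC=C(C)C
F6 | step 5 | 5-{hydroxy[4-oxo-5-(2,4,5-trimethoxyphenyl)-4H-pyran-2-yl]methylidene}-2,2-dimethyl-1,3-dioxane-4,6-dione | CC1(C)OC(=O)C(=C(O)c2cc(=O)c(-c3cc(OC)c(OC)cc3OC)co2)C(=O)O1
F7 | step 5 | 2-acetyl-5-(2,4,5-trimethoxyphenyl)-4H-pyran-4-one | CC(=O)c1cc(=O)c(-c2cc(OC)c(OC)cc2OC)co1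
F8 | step 5 | 4,4,4-trifluoro-1-[4-oxo-5-(2,4,5-trimethoxyphenyl)-4H-pyran-2-yl]butane-1,3-dione | O=C(CC(=O)C(F)(F)F)c1cc(=O)c(-c2cc(OC)c(OC)cc2OC)co1
F9 | step 3 | chlorido(2,4,5-trimethoxyphenyl)zinc | COc1cc(OC)c([Zn]Cl)cc1OC
A1 | alternative 1 | 7-methoxy-5-(methoxymethoxy)-6-(3-methylbut-2-enyl)-3-(2,4,5-trimethoxyphenyl)-4H-chromen-4-one | COCOc1c(CC=C(C)C)c(OC)cc2occ(-c3cc(OC)c(OC)cc3OC)c(=O)c12
A2 | alternative 1 | 7-methoxy-5-(methoxymethoxy)-2,2-dimethyl-6-(3-methylbut-2-enyl)-4H-1,3-benzodioxin-4-one | COCOc1c(CC=C(C)C)c(OC)cc2OC(C)(C)OC(=O)c12
A3 | alternative 1 | (E)-[2-methoxy-1-(2,4,5-trimethoxyphenyl)ethenyl]lithium | [Li]/C(=C\OC)c1cc(OC)c(OC)cc1OC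
A4 | alternative 2 | 3-(2-hydroxy-4,5-dimethoxyphenyl)-5,7-dimethoxy-6-(3-methylbut-2-enyl)-4H-chromen-4-one | COc1cc(O)c(-c2coc3cc(OC)c(CC=C(C)C)c(OC)c3c2=O)cc1OC
A5 | alternative 2 | 3-ethynyl-5,7-dimethoxy-6-(3-methylbut-2-enyl)-4H-chromen-4-one | C#Cc1coc2cc(OC)c(CC=C(C)C)c(OC)c2c1=O
A6 | alternative 2 | pentacarbonyl[methoxy(1-methoxyethenyl)methylidene]chromium | COC(=C)C(OC)=[Cr](=C=O)(=C=O)(=C=O)(=C=O)=C=O
A7 | alternative 3 | 5,7-dimethoxy-6-(3-methylbut-2-enyl)-3-(2,4,5-trimethoxyphenyl)-4H-chromen-4-one | COc1cc(OC)c(-c2coc3cc(OC)c(CC=C(C)C)c(OC)c3c2=O)cc1OC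
A8 | alternative 3 | 3,5-dimethoxy-4-(3-methylbut-2-enyl)-2-(trimethylsilyl)phenyl trifluoromethanesulfonate | COc1cc(OS(=O)(=O)C(F)(F)F)c([Si](C)(C)C)c(OC)c1CC=C(C)C
A9 | alternative 3 | methyl (Z)-3-hydroxy-2-(2,4,5-trimethoxyphenyl)prop-2-enoate | COC(=O)/C(=C\O)c1cc(OC)c(OC)cc1OC
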